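- The easy step comes first: the north and south-east runs differ ten times in charge, yet at 90.0 s they read target 62% and 64%. So I reckon in percent of the charge.

| setting | north | south-east | midnight | dusk | noon | dawn |
|---|---|---|---|---|---|---|
| substrate | 0.13 mM | 1.4 mM | 0.25 mM | 0.50 mM | 1.0 mM | 2.0 mM |
| remark | run made earlier | run made earlier |  |  |  |  |
| time |  |  | 3.0 min | 3.0 min | 3.0 min | 3.0 min |

| run | time / s | target / % | substrate / % |
|---|---|---|---|
| north | 12.0 | 17 | 70 |
| north | 30.0 | 36 | 40 |
| north | 60.0 | 55 | 21 |
| north | 90.0 | 62 | 13 |
| south-east | 10.0 | 19 | 69 |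
| south-east | 15.0 | 21 | 62 |
| south-east | 40.0 | 44 | 34 |
| south-east | 90.0 | 64 | 17 |

(each reading ± 2 percentage points)

- "hardly changes" means that all values lie within two and a half points (for a concentration: within two and a half percent of the largest)

1. [target] at the end for midnight, dusk, noon, dawn, in this order
2. how the row runs (falls, then rises / rises, then falls / rises all the way / hardly changes / falls all the way)

- I take the rate of target as k_c times S, where S is substrate as a fraction of the charge. Integrated, target at any time is k_c times the area under the substrate curve.
- By trapezoids, that area up to 90.0 s is 34.4 s in the north run and 36.5 s in the south-east run. Target over area gives 0.0180 s⁻¹ and 0.0175 s⁻¹.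
- Their mean, read from scattered readings, is 0.0178 s⁻¹: this is k_c, the capture constant, a first-order rate constant for target made per unit of substrate area.
- Way one extends the area. Over the last two readings of each run, substrate decays at a mean constant λ of 0.0149 s⁻¹. From a mean last reading of 15.0%, that leaves 3.92% at 3.0 min. The closed-form tail, the drop in S over λ, then lifts a mean target of 63.0% to 76.2%.
- Way two holds target at a fixed share of the substrate lost, 74.1%, and gives 71.2%, which is less than way one.
- Way two is the one that cheats: the north share climbs from 56.7% at 12.0 s to 71.3% at 90.0 s. Target over area in that run reads 0.0179 s⁻¹ at 30.0 s and 0.0180 s⁻¹ at 90.0 s.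
- So I commit to 76.2%, which is 0.191 mM for midnight and 1.52 mM for dawn.
- The forecast gives 0.195 mM, 0.39 mM, 0.78 mM and 1.56 mM, so rises all the way, on the ground that “Target therefore scales with the charge”. Its dawn value is 78.0% of the charge, above my figure.
- The flasks give 0.187 mM, 0.373 mM, 0.747 mM and 1.49 mM, so rises all the way.

    substrate ⇌ intermediate A (K = 0.400, k = 0.0180 s⁻¹)
    substrate → target (k = 0.0190 s⁻¹)
    intermediate A ⇌ intermediate B (K = 7.80, k = 0.0210 s⁻¹)
    intermediate A ⇌ intermediate C (K = 0.460, k = 0.0160 s⁻¹)
    intermediate B → intermediate D (k = 0.00730 s⁻¹)
    intermediate D → side product (k = 0.0200 s⁻¹)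
    intermediate C ⇌ intermediate B (k = 0.00240 s⁻¹)

- At 3.00 min, target stands at 74.7% of the charge in midnight and 74.7% in dawn.
- In dawn, substrate falls from 12.3% at 1.50 min to 3.15% at 3.00 min, and k_c times the area under that decay gives 11 percentage points of new target. Dawn's target rises by 11 points.

The readings were computed for an exercise; noise was put on by code.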